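## The problem

1. Target 20 is a 4H-chromen-4-one. Ring A is the benzene ring (C4a, C5, C6, C7, C8, C8a), ring B is the 4-pyranone (O1, C2, C3, C4, C4a, C8a), and an unbranched C20 chain sits on C2.
2. It has no stereocentre and no double-bond geometry, so the whole problem is connectivity and regiochemistry.
3. The hard part is ring A. All six carbons are substituted, oxygen (C5, C7, C8a) alternating with carbon (C4a, C6, C8), so no ring C–H is left for late correction and each group must be placed without ambiguity.
4. Placing these groups one at a time on a benzenetriol nucleus is treacherous: that nucleus reacts through its triketo tautomer (geminal C-methylation, O- against C-acylation), and its three hydroxyl groups must be told apart.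
5. The chain holds two thirds of the carbon atoms but no handle; it must be joined exactly at C2, and once it is on, every intermediate is waxy and poorly soluble in polar media, so later steps must be few and run in ether, chlorinated or aromatic solvents.
6. The groups that dislike rough treatment are ring B (opened at C2 by hydroxide or alkoxide) and the free 5,7-dihydroxyarene (oxidised by air in base); the 5-OH is chelated to the C4 carbonyl and inert, the 7-OH is acidic and exposed.
7. The feature that opens another plan is the C4a=C8a bond, which belongs to both rings: in a monocyclic 4-pyranone these atoms are C3 and C2, an enol ether double bond with little aromatic stabilisation that can serve as the ene end of a dienylketene.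
8. The other four atoms of ring A, C5(O), C6(CH3), C7(O) and C8(CH3), show the polarity alternation of a ketene carbonyl carbon, the two carbons of a 1-oxypropyne and a methyl-bearing ketene α-carbon, so ring A can be grown on ring B in one operation instead of the reverse.

## Retrosynthesis

**20 from 19.**
- Only the O7–Si bond is cut.
- The ynol ether that delivers C6 and C7 must carry some group on oxygen. A triisopropylsilyl group stabilises the alkyne and leaves under buffered fluoride, which touches neither ring B nor the chelated 5-OH.
- An alkyl ether at O7, wedged between two methyl groups, would need a boron halide at the end.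
- The skeleton is not simplified. The cut only defines what the key step must deliver.

**19 from 11 and 14.**
- Ring A is taken apart at C4a–C5, C5–C6 and C7–C8, and C8–C8a is re-routed. In diazo ketone 11 the atom C8a carries the carbonyl carbon that will become C5, and C8 hangs on that carbon as the diazo carbon.
- Against the neighbouring cuts:
  - Cutting ring B, the usual choice, leaves the whole difficulty in the precursor.
  - A ketene hung on pyranone C3 (C4a) instead of C2 (C8a) would put the new hydroxyl group on C8.
  - A cyclobutenone-based variant would need a 4-acylcyclobutenone, whose vinylketene closes on its own acyl oxygen.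
- Only the chosen mapping gives O, CH3, O, CH3 in the right places.
- The precursors are a monocyclic, 2,6-disubstituted pyranone and a C3 alkyne, against a bicyclic product with a hexasubstituted arene.
- The forward reaction must run Wolff shift, regioselective (2+2) addition, 4π opening and 6π closure in one flask, through 15, 16, 17 and 18.

**11 from 7 and 10.**
- The bond between the acyl carbon (future C5) and the diazo carbon (future C8) is cut.
- The neighbouring choice, an ethyl ketone followed by diazo transfer, costs several more operations and brings a Grignard reagent next to ring B.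
- Acylation of diazoethane 10, made from nitrosourea 8, by acid chloride 9 forms the bond at once.
- Precursor 7 is a plain carboxylic acid.
- The forward reaction must acylate the diazo carbon faster than 10 adds as a dipole to ring B, and the HCl must be scavenged.

**7 from 3 and 4.**
- Ring B is cut at C4a–C8a (Claisen bond) and O1–C8a (cyclodehydration).
- A 1,3,5-tricarbonyl array closes to a 4-pyranone by itself in acid. Oxalate 4 brings C8a and the future C5 as a ready-made C2 unit, and these two atoms are later moved into their 1,3 relation by the Wolff shift.
- A cut on the chain side of C4 would need an acylpyruvate partner more acidic than any enolate that could attack it.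
- The precursor 3 is an open-chain β-diketone.
- The forward reaction must acylate its CH3 terminus and not its C5 methylene; intermediates 5 and 6 are not isolated.

**3 from 1 and 2.**
- The chain is cut one carbon out from C2, between the first and second carbon of the side chain.
- Diketone 1 is symmetrical, so its dianion has only one kind of terminal carbon. Bromide 2 is an unfunctionalised primary halide, so the join is a plain SN2 reaction in the first step.
- An acyl disconnection at C2 would need a C21 acyl donor and a mixed Claisen condensation.

**14 from 12.**
- The C–O and O–Si bonds of the ynol ether are cut.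
- Oxidation of acetylide 12 to ynolate 13 and O-silylation give 14 in one flask. No other route to a 1-oxypropyne is shorter.

## Roads not taken

**Alternative 1:** (the most obvious route)
- **Cut:** O1–C2 and C2–C3, ring B last.
- **Forward:** 2,4,6-trihydroxy-3,5-dimethylacetophenone A1 is O-acylated with heneicosanoyl chloride A2. The acyl group is moved to the acetyl carbon by Baker–Venkataraman rearrangement to give diketone A3, and acid closes ring B to 20.
- **Why the chosen plan is better:**
  - This plan leaves ring A, the real difficulty, to the preparation of A1. A1 has to be made group by group on a benzenetriol nucleus, where C-methylation competes with geminal dimethylation and dearomatisation.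
  - Three phenols compete for A2, so either protecting groups or extra equivalents of the C21 acyl chloride are spent.
  - Arene preparation, protection, acylation, rearrangement, closure and deprotection together are not shorter than the chosen route, and no step forms more than one skeletal bond.

**Alternative 2:**
- **Cut:** C4–C4a, C3–C4 and O1–C2, three components around C4.
- **Forward:** 2-iodo-3,5-dimethoxy-4,6-dimethylphenol A4, docos-1-yne A5 and carbon monoxide A6 are joined with PdCl2(PPh3)2 and a secondary amine. This is a carbonylative Sonogashira coupling to alkynone A7, followed by 6-endo-dig oxa-Michael closure and cleavage of two methyl ethers.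
- **Why the chosen plan is better:**
  - Oxidative addition of zerovalent palladium into a C–I bond flanked by two oxygen substituents on a very electron-rich ring is slow, so direct coupling without CO insertion can compete.
  - A7 can also close in the 5-exo mode.
  - Ring A is again built by decoration, and the ether at O7 between two methyl groups must be cleaved last.

**Alternative 3:**
- **Cut:** C4a–C5 and O1–C2, the biomimetic fold.
- **Forward:** the pyranone-masked tetraketo acid 4-hydroxy-3,5-dimethyl-6-(2,4-dioxotetracosyl)-2H-pyran-2-one A8 is opened and folded with Mg(OMe)2 in methanol. The C4a methylene attacks the C5 carboxyl carbon (Claisen mode) to give A3, which acid closes to 20.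
- **In its favour:** the two C-methyl groups block the aldol modes that start from C6 and C8, because those carbons would become quaternary.
- **Why the chosen plan is better:**
  - Aldol closure of the C3 methylene onto the C7 carbonyl stays open.
  - A8 must be assembled by repeated polyanion acylations. In each of these the product is more acidic than the nucleophile, so base and material are wasted.
  - That run-up is at least as long as the whole chosen route, and A8 is hardly simpler than 20.
  - In the chosen plan ring B itself is the mask of the triketone part, and the closure onto C4a has no competitor.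

Key step: step 5

Assumption: the side chain of the SMILES string is read as an unbranched icosyl group (twenty carbons), so bromide 2 carries nineteen.

## Steps

Step 1
Reactants: 1 pentane-2,4-dione; 2 1-bromononadecane
Product: 3 tetracosane-2,4-dione
Conditions: LiN(iPr)2 (2.1 equiv), THF, 0 °C; then 2, 0 °C to rt; aq. HCl
Reagents that add atoms: none
Why: γ-Alkylation of a β-diketone dianion: the second, less stabilised carbanion at the terminal carbon is the more nucleophilic site and displaces the primary bromide by SN2, so C3 stays unalkylated. The symmetry of 1 leaves no regiochemical choice.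

Step 2
Reactants: 3 tetracosane-2,4-dione; 4 diethyl oxalate
Product: 7 6-icosyl-4-oxo-4H-pyran-2-carboxylic acid, via trioxo ester 5 (not isolated), via pyranone ethyl ester 6 (not isolated)
Conditions: LiN(iPr)2 (2.1 equiv), THF, −78 to 0 °C; added to 4 (3 equiv), THF, −78 °C; aq. HCl; then conc. HCl–AcOH, 100 °C
Reagents that add atoms: water, O
Why: Terminal Claisen acylation of a β-diketone dianion: the second deprotonation of 3 takes the CH3 group in preference to the more hindered C5 methylene, and inverse addition to excess 4 at low temperature should stop at monoacylation. Hot acid then closes the 1,3,5-tricarbonyl array of 5 by attack of the C6 enol oxygen on the C2 ketone and loss of water, as in the classical chelidonic acid synthesis, and hydrolyses ester 6.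

Step 3
Reactants: 7 6-icosyl-4-oxo-4H-pyran-2-carboxylic acid; 8 N-ethyl-N-nitrosourea
Product: 11 2-(2-diazopropanoyl)-6-icosyl-4H-pyran-4-one, via acid chloride 9 (not isolated), via diazoethane 10 (not isolated)
Conditions: 7, (COCl)2, DMF (cat.), CH2Cl2, rt, then evaporation; separately 8, aq. KOH, Et2O, 0 °C, ether layer dried; the two combined with Et3N, Et2O–CH2Cl2, −20 to 0 °C
Reagents that add atoms: oxalyl chloride, O=C(Cl)C(=O)Cl (the chlorine of 9)
Why: Acylation of a diazoalkane by an acid chloride, the first stage of the Arndt–Eistert sequence with diazoethane in place of diazomethane. Et3N takes up the HCl (Newman–Beal modification), which is safe here because 9 has no α-hydrogen and cannot form a ketene.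

Step 4
Reactants: 12 prop-1-ynyllithium
Product: 14 triisopropyl(prop-1-yn-1-yloxy)silane, via lithium ynolate 13 (not isolated)
Conditions: t-BuOOH, LiN(SiMe3)2, THF, −78 °C; then 12, −78 to 0 °C; iPr3SiOTf, −78 to 0 °C
Reagents that add atoms: tert-butyl hydroperoxide, CC(C)(C)OO; triisopropylsilyl trifluoromethanesulfonate, CC(C)[Si](OS(=O)(=O)C(F)(F)F)(C(C)C)C(C)C
Why: Oxidation of a lithium acetylide by lithium tert-butyl peroxide, in which the acetylide carbon attacks the peroxide oxygen, gives ynolate 13. The bulky silyl triflate traps ynolates on oxygen, whereas small silyl groups go to carbon.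

Step 5
Reactants: 11 2-(2-diazopropanoyl)-6-icosyl-4H-pyran-4-one; 14 triisopropyl(prop-1-yn-1-yloxy)silane
Product: 19 5-hydroxy-2-icosyl-6,8-dimethyl-7-(triisopropylsiloxy)-4H-chromen-4-one, via methyl pyranonyl ketene 15 (not isolated), via cyclobutenone 16 (not isolated), via dienylketene 17 (not isolated), via cyclohexadienone 18 (not isolated)
Conditions: 14 (2.5 equiv), toluene (degassed, dilute in 11), hν (405–450 nm LED), 20 °C; then 110 °C in the dark
Reagents that add atoms: none
Why: Proposed new method: the closest known reaction types are the Danheiser benzannulation in its diazo ketone (photo-Wolff) form and the Smith–Hoehn ketene–alkyne phenol synthesis, both shown with alkenyl, aryl and five-membered heteroaryl groups as the ene part but not with the C2=C3 bond of a 4-pyranone. Excitation of the n→π* band of 11 expels N2 and the pyranonyl group migrates from the carbonyl carbon to the diazo carbon (Wolff rearrangement, new C8–C8a bond) to give ketene 15, while ring B, which absorbs only at much shorter wavelength, stays in the ground state. The methyl-bearing, nucleophilic carbon of ynol ether 14 attacks the ketene carbonyl carbon and the zwitterion collapses, a net (2+2) closure of the four-membered ring of 16 that forms C5–C6 and C7–C8 and, through the polarity of 14, fixes the alternation O, CH3, O, CH3. At 110 °C 16 undergoes reversible conrotatory 4π opening (C5–C8 cleaved) to 17; the methyl donor should prefer outward and the π-accepting pyranonyl group inward rotation, which is the productive sense, and the other isomer can return to 16. Ring A then closes by thermal disrotatory 6π electrocyclisation of the ketene carbon C5 onto pyranone C3 (the future C4a), and the C4a–H of 18, which lies between two carbonyl groups, enolises at once to the chelated phenol 19. This closure costs only the small resonance energy of a 4-pyranone, less than that of the benzene, furan or indole rings of the known cases, and pyranone C3 is the only carbon within reach, so no regioisomer can arise. The single stereocentres of 16 (the ring carbon bearing CH3 and pyranonyl) and of 18 (C4a) are formed racemic and are erased on aromatisation, so nothing has to be controlled. The selectivity that the step needs is Wolff shift against 1,2-hydrogen shift from the CH3 group of the carbene, and (2+2) capture of 15 against its dimerisation; direct singlet excitation of the s-Z conformer, dilution of 11 and an excess of 14 serve both.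

Step 6
Reactants: 19 5-hydroxy-2-icosyl-6,8-dimethyl-7-(triisopropylsiloxy)-4H-chromen-4-one
Product: 20 5,7-dihydroxy-2-icosyl-6,8-dimethyl-4H-chromen-4-one
Conditions: Bu4NF, AcOH, THF, 0 °C
Reagents that add atoms: none
Why: Fluoride cleavage of an aryl silyl ether: the phenoxide is a good leaving group from silicon, so even the ether flanked by two methyl groups should fall at 0 °C. The AcOH buffer keeps the medium from becoming basic enough to open ring B or to let the free dihydroxyarene oxidise.

## Compound list

1 | pentane-2,4-dione (acetylacetone) | CC(=O)CC(C)=O | starting material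
2 | 1-bromononadecane | CCCCCCCCCCCCCCCCCCCBr | starting material
3 | tetracosane-2,4-dione | CCCCCCCCCCCCCCCCCCCCC(=O)CC(C)=O | intermediate
4 | diethyl oxalate | CCOC(=O)C(=O)OCC | starting material
5 | ethyl 2,4,6-trioxohexacosanoate | CCCCCCCCCCCCCCCCCCCCC(=O)CC(=O)CC(=O)C(=O)OCC | intermediate
6 | ethyl 6-icosyl-4-oxo-4H-pyran-2-carboxylate | CCCCCCCCCCCCCCCCCCCCc1cc(=O)cc(C(=O)OCC)o1 | intermediate
7 | 6-icosyl-4-oxo-4H-pyran-2-carboxylic acid | CCCCCCCCCCCCCCCCCCCCc1cc(=O)cc(C(=O)O)o1 | intermediate
8 | N-ethyl-N-nitrosourea | CCN(N=O)C(N)=O | starting material
9 | 6-icosyl-4-oxo-4H-pyran-2-carbonyl chloride | CCCCCCCCCCCCCCCCCCCCc1cc(=O)cc(C(=O)Cl)o1 | intermediate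
10 | diazoethane | CC=[N+]=[N-] | intermediate
11 | 2-(2-diazopropanoyl)-6-icosyl-4H-pyran-4-one | CCCCCCCCCCCCCCCCCCCCc1cc(=O)cc(C(=O)C(C)=[N+]=[N-])o1 | intermediate
12 | prop-1-ynyllithium | [Li]C#CC | starting material
13 | lithium prop-1-yn-1-olate | CC#C[O-].[Li+] | intermediate
14 | triisopropyl(prop-1-yn-1-yloxy)silane | CC#CO[Si](C(C)C)(C(C)C)C(C)C | intermediate
15 | 2-(6-icosyl-4-oxo-4H-pyran-2-yl)prop-1-en-1-one (methyl pyranonyl ketene) | CCCCCCCCCCCCCCCCCCCCc1cc(=O)cc(C(C)=C=O)o1 | intermediate
16 | 4-(6-icosyl-4-oxo-4H-pyran-2-yl)-2,4-dimethyl-3-(triisopropylsiloxy)cyclobut-2-en-1-one (racemic) | CCCCCCCCCCCCCCCCCCCCc1cc(=O)cc(C2(C)C(=O)C(C)=C2O[Si](C(C)C)(C(C)C)C(C)C)o1 | intermediate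
17 | (3E)-4-(6-icosyl-4-oxo-4H-pyran-2-yl)-2-methyl-3-(triisopropylsiloxy)penta-1,3-dien-1-one (pyranone ring cis to the ketene arm) | O=C=C(C)/C(O[Si](C(C)C)(C(C)C)C(C)C)=C(/C)c1cc(=O)cc(CCCCCCCCCCCCCCCCCCCC)o1 | intermediate
18 | 2-icosyl-6,8-dimethyl-7-(triisopropylsiloxy)-4aH-chromene-4,5-dione (racemic) | CCCCCCCCCCCCCCCCCCCCC1=CC(=O)C2C(=O)C(C)=C(O[Si](C(C)C)(C(C)C)C(C)C)C(C)=C2O1 | intermediate
19 | 5-hydroxy-2-icosyl-6,8-dimethyl-7-(triisopropylsiloxy)-4H-chromen-4-one | CCCCCCCCCCCCCCCCCCCCc1cc(=O)c2c(O)c(C)c(O[Si](C(C)C)(C(C)C)C(C)C)c(C)c2o1 | intermediate
20 | 5,7-dihydroxy-2-icosyl-6,8-dimethyl-4H-chromen-4-one | CCCCCCCCCCCCCCCCCCCCc1cc(=O)c2c(O)c(C)c(O)c(C)c2o1 | target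

## Step count and least certain steps

Total steps: 6. Longest linear sequence: 5 (steps 1, 2, 3, 5, 6). Step 4 is a one-step side branch.

**Step 5 (key step, proposed new method).**
- The most likely failure is loss of the carbene to 1,2-hydrogen migration from its methyl group. This competes with the Wolff shift whenever 11 reacts from its s-E conformer or through the triplet.
- Next comes slow (2+2) capture of the hindered disubstituted ketene 15, which leaves time for dimerisation or hydration.
- Last is a 1,5-hydrogen shift in the unproductive geometric isomer of 17, which would drain the equilibrium between 16 and 17.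
- The fallback uses known chemistry with ring A bought and ring B closed last. It sets out from 2 and comes back at 20. The dianion of ethyl acetoacetate (LiN(iPr)2, 2 equiv, THF, 0 °C) is alkylated at its terminal carbon with 2 to give ethyl 3-oxotricosanoate F1. F1 is then heated without solvent or catalyst at about 240 °C with 2,4-dimethylbenzene-1,3,5-triol F2 (Mentzer pyrone synthesis). The acylketene from F1 acylates the only free ring carbon of F2, and either of the two equivalent flanking hydroxyl groups closes ring B with loss of water to give 20 directly.

**Step 3.**
- Diazoethane may add as a 1,3-dipole to the C2=C3 bond of ring B, which is activated by both the ring carbonyl and the acyl chloride.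
- Incompletely scavenged HCl may protonate 11 with loss of nitrogen.
- The fallback sets out from 9 and comes back at 11 without any diazoalkane. Acid chloride 9 is treated with MeNH(OMe)·HCl and Et3N to give 6-icosyl-N-methoxy-N-methyl-4-oxo-4H-pyran-2-carboxamide F3. EtMgBr in THF at −78 °C gives 6-icosyl-2-propanoyl-4H-pyran-4-one F4. LiN(SiMe3)2 and CF3CO2CH2CF3 at −78 °C give 4,4,4-trifluoro-1-(6-icosyl-4-oxo-4H-pyran-2-yl)-2-methylbutane-1,3-dione F5. Detrifluoroacetylative diazo transfer (MsN3, Et3N, water, MeCN) then gives 11.

**Step 2.**
- Proton transfer from the first-formed, more acidic trioxo ester to unreacted dianion would stall the acylation.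
- A second attack on the new α-keto ester carbonyl, or deprotonation at the C5 methylene instead of the CH3 group, would erode the material.
- The fallback forms ring B before the chain is joined, so the regiochemical question disappears. It sets out from 1 and 4 and comes back at 7. Symmetrical 1 is condensed with 4 (NaOEt, EtOH) to give ethyl 2,4,6-trioxoheptanoate F6. Hot conc. HCl closes and hydrolyses it to 6-methyl-4-oxo-4H-pyran-2-carboxylic acid F7. The dianion of F7 (carboxylate and lateral carbanion; LiN(iPr)2, 2 equiv, THF, −78 °C) is alkylated at the methyl carbon with 2 to give 7.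

**Step 4.**
- Silylation of ynolate 13 at carbon instead of oxygen, hydrolysis of the ynol ether on work-up or silica, and loss on evaporation are the risks.
- The fallback changes the oxygen substituent and therefore the endgame. It sets out from 11 and comes back at 20. Commercial ethoxyacetylene is lithiated (n-BuLi) and methylated (MeI) to give 1-ethoxyprop-1-yne F8. F8 is used in place of 14 under the conditions of step 5 to give 7-ethoxy-5-hydroxy-2-icosyl-6,8-dimethyl-4H-chromen-4-one F9. BBr3 in CH2Cl2 (−78 °C to rt) cleaves the ethyl ether to give 20.

## Further compounds

F1 | step 5 | ethyl 3-oxotricosanoate | CCCCCCCCCCCCCCCCCCCCC(=O)CC(=O)OCC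
F2 | step 5 | 2,4-dimethylbenzene-1,3,5-triol | Cc1c(O)cc(O)c(C)c1O
F3 | step 3 | 6-icosyl-N-methoxy-N-methyl-4-oxo-4H-pyran-2-carboxamide | CCCCCCCCCCCCCCCCCCCCc1cc(=O)cc(C(=O)N(C)OC)o1
F4 | step 3 | 6-icosyl-2-propanoyl-4H-pyran-4-one | CCCCCCCCCCCCCCCCCCCCc1cc(=O)cc(C(=O)CC)o1
F5 | step 3 | 4,4,4-trifluoro-1-(6-icosyl-4-oxo-4H-pyran-2-yl)-2-methylbutane-1,3-dione (racemic) | CCCCCCCCCCCCCCCCCCCCc1cc(=O)cc(C(=O)C(C)C(=O)C(F)(F)F)o1
F6 | step 2 | ethyl 2,4,6-trioxoheptanoate | CC(=O)CC(=O)CC(=O)C(=O)OCC
F7 | step 2 | 6-methyl-4-oxo-4H-pyran-2-carboxylic acid | Cc1cc(=O)cc(C(=O)O)o1
F8 | step 4 | 1-ethoxyprop-1-yne | CCOC#CC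
F9 | step 4 | 7-ethoxy-5-hydroxy-2-icosyl-6,8-dimethyl-4H-chromen-4-one | CCCCCCCCCCCCCCCCCCCCc1cc(=O)c2c(O)c(C)c(OCC)c(C)c2o1
A1 | alternative 1 | 1-(2,4,6-trihydroxy-3,5-dimethylphenyl)ethan-1-one | CC(=O)c1c(O)c(C)c(O)c(C)c1O
A2 | alternative 1 | heneicosanoyl chloride | CCCCCCCCCCCCCCCCCCCCC(=O)Cl
A3 | alternative 1 | 1-(2,4,6-trihydroxy-3,5-dimethylphenyl)tricosane-1,3-dione | CCCCCCCCCCCCCCCCCCCCC(=O)CC(=O)c1c(O)c(C)c(O)c(C)c1O
A4 | alternative 2 | 2-iodo-3,5-dimethoxy-4,6-dimethylphenol | Oc1c(I)c(OC)c(C)c(OC)c1C
A5 | alternative 2 | docos-1-yne | CCCCCCCCCCCCCCCCCCCCC#C
A6 | alternative 2 | carbon monoxide | [C-]#[O+]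
A7 | alternative 2 | 1-(2-hydroxy-4,6-dimethoxy-3,5-dimethylphenyl)tricos-2-yn-1-one | CCCCCCCCCCCCCCCCCCCCC#CC(=O)c1c(O)c(C)c(OC)c(C)c1OC
A8 | alternative 3 | 4-hydroxy-3,5-dimethyl-6-(2,4-dioxotetracosyl)-2H-pyran-2-one | CCCCCCCCCCCCCCCCCCCCC(=O)CC(=O)Cc1oc(=O)c(C)c(O)c1C
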